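**Plan**

Numbering: lactone ring O1/C2–C6. Side chain C1'–C10', with the C1'=C2' alkene, OAc on C4', OH on C6' and C8', and phenyl on C10'.
Cuts: (a) the C1'=C2' alkene is cut by cross-metathesis into vinyl lactone 16 and terminal alkene 11. (b) In 11 the free O6' is tied back onto C2' and iodine is placed on C1', which gives the temporary oxane 9. (c) 9 is cut at C5'–C6', O–C6' and C4'–OAc (Prins) into iodohydrin 3, aldehyde 7 and acetic acid.
Enabling feature: O6', C6', C5', C4', C3' and C2' form a six-atom row, so alkene carbon C2' can hold the C6' oxygen in an oxane ring. The all-equatorial chair of that ring is the 4',6'-anti pattern. Its exocyclic C4' oxygen arrives already acetylated, and its ring oxygen is the masked C6' hydroxyl.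
Forward: fragments A (3) and B (7) are joined with closure of the oxane (step 6), and zinc opens that ring again (step 7). The dihydropyranone ring is made separately by ring-closing metathesis (step 10) and attached by cross-metathesis (step 11). Desilylation ends the route.
Stereochemistry: C8' comes from a Noyori hydrogenation. C6' and C4' come from the chair Prins transition state, controlled by the sacrificial C2' centre, which derives from (R)-epichlorohydrin and is erased in step 7. Lactone C6 comes from a Brown allylboration, and the E geometry from thermodynamic control in the cross-metathesis.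

Key step: step 6

Remark: keto ester 4 and the pentane solution of (−)-Ipc2B(allyl) are taken as catalogue items; where a descriptor changes along the route (C4', C6'), only CIP priorities change and no centre is inverted.

**Step 1**
Reactants: 1 (R)-epichlorohydrin
Product: 2 (R)-1-chloropent-4-en-2-ol
Conditions: CH2=CHMgBr (1.2 equiv), CuI (10 mol %), THF, −40 to −20 °C; aqueous work-up
Reagents that add atoms: vinylmagnesium bromide, C=C[Mg]Br
Why: Copper-catalysed Grignard opening of a terminal epoxide occurs at the unsubstituted ring carbon faster than chloride displacement, so the stereocentre of 1 should pass unchanged into 2.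

**Step 2**
Reactants: 2 (R)-1-chloropent-4-en-2-ol
Product: 3 (R)-1-iodopent-4-en-2-ol
Conditions: NaI (5 equiv), butan-2-one, 80 °C, dark
Reagents that add atoms: sodium iodide, [Na+].[I-]
Why: Finkelstein exchange, driven by precipitation of NaCl, should turn the primary chloride into the iodide needed for the later zinc insertion without touching the carbinol centre.

**Step 3**
Reactants: 4 ethyl 3-oxo-5-phenylpentanoate
Product: 5 ethyl (R)-3-hydroxy-5-phenylpentanoate
Conditions: H2 (50 bar), RuCl2[(R)-BINAP] (0.5 mol %), EtOH, 50 °C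
Reagents that add atoms: none
Why: In the Noyori asymmetric hydrogenation of a β-keto ester, chelation of ketone and ester to the (R)-BINAP ruthenium hydride exposes one carbonyl face, which should set C8' as R.

**Step 4**
Reactants: 5 ethyl (R)-3-hydroxy-5-phenylpentanoate
Product: 6 ethyl (R)-3-(tert-butyldiphenylsilyloxy)-5-phenylpentanoate
Conditions: TBDPSCl (1.2 equiv), imidazole (2.5 equiv), DMF, rt
Reagents that add atoms: tert-butyldiphenylsilyl chloride, CC(C)(C)[Si](Cl)(c1ccccc1)c1ccccc1
Why: This is an imidazole-assisted silylation of a secondary alcohol, and TBDPS is chosen because it should withstand the acid of step 6 and the zinc of step 7.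

**Step 5**
Reactants: 6 ethyl (R)-3-(tert-butyldiphenylsilyloxy)-5-phenylpentanoate
Product: 7 (R)-3-(tert-butyldiphenylsilyloxy)-5-phenylpentanal
Conditions: DIBAL-H (1.1 equiv), CH2Cl2, −78 °C; aq Rochelle salt
Reagents that add atoms: none
Why: Low-temperature DIBAL-H reduction of an ester is a standard way to stop at the aldehyde, and the base-free conditions should leave the β-silyloxy centre C8' untouched.

**Step 6**
Reactants: 3 (R)-1-iodopent-4-en-2-ol; 7 (R)-3-(tert-butyldiphenylsilyloxy)-5-phenylpentanal
Product: 9 (2R,4S,6S)-2-(iodomethyl)-6-[(2R)-2-(tert-butyldiphenylsilyloxy)-4-phenylbutyl]oxan-4-yl acetate (all-cis oxane), via oxocarbenium ion 8 (not isolated)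
Conditions: BF3·OEt2 (2 equiv, promoter), AcOH (5 equiv), TMSOAc (4 equiv), cyclohexane, 0 °C to rt; aq NaHCO3
Reagents that add atoms: acetic acid, CC(=O)O; trimethylsilyl acetate, CC(=O)O[Si](C)(C)C (same acetate pool)
Why: BF3·OEt2 condenses alcohol 3 and aldehyde 7 to the (E)-oxocarbenium ion 8, whose carbon C6' is attacked by the terminal alkene carbon C5' while acetate adds to the positive charge building up at C4', so the C5'–C6' bond, the ring O–C6' bond and the C4'–OAc bond all arise in one flask. The closest known reaction type is the acetoxy-terminated Prins cyclisation of homoallylic alcohols with aliphatic aldehydes under BF3·OEt2/AcOH/TMSOAc. The single ring formed, the oxane O/C6'/C5'/C4'/C3'/C2', closes 6-endo-trig at the alkene through a chair transition state. C6' is controlled by the sacrificial centre C2', since the CH2I group and the C7' chain both sit equatorial on that chair (2,6-cis), and C4' is controlled by equatorial capture of the oxan-4-yl cation, so the all-cis ring should result, which is the 4',6'-anti pattern of the open chain; C8' lies outside the ring and is only carried along. The step needs acetate rather than fluoride as the terminating nucleophile (excess AcOH and fluoride-scavenging TMSOAc), survival of the C8' ether (acid-stable TBDPS) and no stereochemical leakage by 2-oxonia-Cope rearrangement with side-chain exchange (the electron-withdrawing CH2I group disfavours the rearranged cation, and TMSOAc removes the water that exchange needs).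

**Step 7**
Reactants: 9 all-cis oxane acetate
Product: 11 (4R,6S,8R)-8-(tert-butyldiphenylsilyloxy)-6-hydroxy-10-phenyldec-1-en-4-yl acetate, via alkylzinc iodide 10 (not isolated)
Conditions: Zn dust (activated, 10 equiv), AcOH (3 equiv), THF, 40 °C, ultrasound
Reagents that add atoms: none
Why: In this Boord-type reductive β-elimination (the ether analogue of the Vasella fragmentation), zinc inserts into the C1'–I bond and organozinc 10 expels the ring oxygen, which erases C2', creates the C1'=C2' terminal alkene and frees only the C6' hydroxyl, while AcOH protonates the zinc alkoxide at once and should hold back acetyl migration.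

**Step 8**
Reactants: 12 acrolein
Product: 14 (S)-hexa-1,5-dien-3-ol, via diisopinocampheyl borinate 13 (not isolated)
Conditions: (−)-Ipc2B(allyl) [(+)-α-pinene series, 1 M in pentane, 1.1 equiv], Et2O, −78 °C; then NaOH, H2O2, 0 °C to rt
Reagents that add atoms: (−)-B-allyldiisopinocampheylborane, C=CCB([C@@H]1C[C@@H]2C[C@@H](C2(C)C)[C@H]1C)[C@@H]1C[C@@H]2C[C@@H](C2(C)C)[C@H]1C
Why: Brown asymmetric allylboration runs through a chair Zimmerman–Traxler transition state in which the isopinocampheyl groups of the (+)-α-pinene series direct the allyl group to the aldehyde face that should give the S carbinol, the future lactone C6.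

**Step 9**
Reactants: 14 (S)-hexa-1,5-dien-3-ol
Product: 15 (S)-hexa-1,5-dien-3-yl acrylate
Conditions: acryloyl chloride (1.3 equiv), Et3N (2 equiv), CH2Cl2, 0 °C
Reagents that add atoms: acryloyl chloride, C=CC(=O)Cl
Why: O-acylation of a secondary alcohol with an acid chloride does not break the C–O bond, so the configuration should be retained.

**Step 10**
Reactants: 15 (S)-hexa-1,5-dien-3-yl acrylate
Product: 16 (S)-6-vinyl-5,6-dihydro-2H-pyran-2-one
Conditions: first-generation Grubbs catalyst RuCl2(=CHPh)(PCy3)2 (5 mol %), Ti(OiPr)4 (0.3 equiv), CH2Cl2 (0.005 M), reflux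
Reagents that add atoms: none
Why: In this ring-closing metathesis the carbene should load on the unhindered allyl terminus and close onto the acrylate to the six-membered lactone, while the oxygen-flanked vinyl group stays out and Ti(OiPr)4 prevents chelation of the carbene by the ester carbonyl.

**Step 11**
Reactants: 11 terminal alkene (4R,6S,8R)-hydroxy acetate; 16 (S)-6-vinyl-5,6-dihydro-2H-pyran-2-one (2 equiv)
Product: 17 (1E,4R,6S,8R)-8-(tert-butyldiphenylsilyloxy)-6-hydroxy-1-[(2S)-6-oxo-3,6-dihydro-2H-pyran-2-yl]-10-phenyldec-1-en-4-yl acetate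
Conditions: second-generation Hoveyda–Grubbs catalyst RuCl2(=CH-C6H4-2-OiPr)(SIMes) (5 mol %), CH2Cl2, 40 °C
Reagents that add atoms: none
Why: Olefin cross-metathesis between a reactive terminal alkene and a slowly dimerising allylic-oxygenated vinyl group should be selective for the cross product, give the E alkene under thermodynamic control, and leave the conjugated ring alkene, the free hydroxyl and the acetate untouched.

**Step 12**
Reactants: 17 silyl ether of the target
Product: 18 (1E,4R,6R,8R)-6,8-dihydroxy-1-[(2S)-6-oxo-3,6-dihydro-2H-pyran-2-yl]-10-phenyldec-1-en-4-yl acetate (target)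
Conditions: HF·pyridine, pyridine, THF, 0 °C to rt, polyethylene vessel
Reagents that add atoms: none
Why: Fluoride-mediated desilylation in a mildly acidic buffered medium should cleave the Si–O bond without touching any stereocentre, the lactone or the acetate, and without the base-induced acetyl migration that a naked fluoride source could cause.

**Compound list**

1 | (R)-epichlorohydrin | ClC[C@H]1CO1 | starting material
2 | (R)-1-chloropent-4-en-2-ol | ClC[C@H](O)CC=C | intermediate
3 | (R)-1-iodopent-4-en-2-ol | IC[C@H](O)CC=C | intermediate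
4 | ethyl 3-oxo-5-phenylpentanoate | CCOC(=O)CC(=O)CCc1ccccc1 | starting material
5 | ethyl (R)-3-hydroxy-5-phenylpentanoate | CCOC(=O)C[C@H](O)CCc1ccccc1 | intermediate
6 | ethyl (R)-3-(tert-butyldiphenylsilyloxy)-5-phenylpentanoate | CCOC(=O)C[C@H](O[Si](c1ccccc1)(c1ccccc1)C(C)(C)C)CCc1ccccc1 | intermediate
7 | (R)-3-(tert-butyldiphenylsilyloxy)-5-phenylpentanal | O=CC[C@H](O[Si](c1ccccc1)(c1ccccc1)C(C)(C)C)CCc1ccccc1 | intermediate
8 | (E)-[(3R)-3-(tert-butyldiphenylsilyloxy)-5-phenylpentylidene][(2R)-1-iodopent-4-en-2-yl]oxonium ion | IC[C@@H](CC=C)/[O+]=C/C[C@H](O[Si](c1ccccc1)(c1ccccc1)C(C)(C)C)CCc1ccccc1 | intermediate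
9 | (2R,4S,6S)-2-(iodomethyl)-6-[(2R)-2-(tert-butyldiphenylsilyloxy)-4-phenylbutyl]oxan-4-yl acetate (all-cis) | IC[C@H]1C[C@@H](OC(C)=O)C[C@@H](C[C@H](O[Si](c2ccccc2)(c2ccccc2)C(C)(C)C)CCc2ccccc2)O1 | intermediate
10 | {(2R,4S,6S)-4-acetoxy-6-[(2R)-2-(tert-butyldiphenylsilyloxy)-4-phenylbutyl]oxan-2-yl}methylzinc iodide | I[Zn]C[C@H]1C[C@@H](OC(C)=O)C[C@@H](C[C@H](O[Si](c2ccccc2)(c2ccccc2)C(C)(C)C)CCc2ccccc2)O1 | intermediate
11 | (4R,6S,8R)-8-(tert-butyldiphenylsilyloxy)-6-hydroxy-10-phenyldec-1-en-4-yl acetate | CC(=O)O[C@H](CC=C)C[C@H](O)C[C@H](O[Si](c1ccccc1)(c1ccccc1)C(C)(C)C)CCc1ccccc1 | intermediate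
12 | acrolein | C=CC=O | starting material
13 | (S)-hexa-1,5-dien-3-yl diisopinocampheylborinate | C=C[C@@H](OB([C@@H]1C[C@@H]2C[C@@H](C2(C)C)[C@H]1C)[C@@H]1C[C@@H]2C[C@@H](C2(C)C)[C@H]1C)CC=C | intermediate
14 | (S)-hexa-1,5-dien-3-ol | C=C[C@@H](O)CC=C | intermediate
15 | (S)-hexa-1,5-dien-3-yl acrylate | C=CC(=O)O[C@H](C=C)CC=C | intermediate
16 | (S)-6-vinyl-5,6-dihydro-2H-pyran-2-one | C=C[C@@H]1CC=CC(=O)O1 | intermediate
17 | (1E,4R,6S,8R)-8-(tert-butyldiphenylsilyloxy)-6-hydroxy-1-[(2S)-6-oxo-3,6-dihydro-2H-pyran-2-yl]-10-phenyldec-1-en-4-yl acetate | CC(=O)O[C@H](C/C=C/[C@@H]1CC=CC(=O)O1)C[C@H](O)C[C@H](O[Si](c1ccccc1)(c1ccccc1)C(C)(C)C)CCc1ccccc1 | intermediate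
18 | (1E,4R,6R,8R)-6,8-dihydroxy-1-[(2S)-6-oxo-3,6-dihydro-2H-pyran-2-yl]-10-phenyldec-1-en-4-yl acetate | CC(=O)O[C@H](C/C=C/[C@@H]1CC=CC(=O)O1)C[C@H](O)C[C@H](O)CCc1ccccc1 | target

Total step count: 12.
Longest linear sequence: 7 steps (steps 3, 4, 5, 6, 7, 11, 12, from 4).

**Steps most likely to fail**

**Step 6.**
- What may go wrong:
  - acid-induced loss of the β-silyloxy group from the activated aldehyde;
  - exchange of side chains after 2-oxonia-Cope rearrangement and hydrolysis;
  - termination of the cyclisation by fluoride instead of acetate.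
- Fallback: a segment-coupling version in which the two fragments are first joined through an ester oxygen. No free aldehyde and no water are then present when the cation forms.
- It sets out from 6 and 3 and comes back to the route at 9.
- Saponification of 6 (LiOH, THF/H2O) should give (R)-3-(tert-butyldiphenylsilyloxy)-5-phenylpentanoic acid F1.
- Carbodiimide esterification of F1 with 3 (DCC, DMAP, CH2Cl2) should give (R)-1-iodopent-4-en-2-yl (R)-3-(tert-butyldiphenylsilyloxy)-5-phenylpentanoate F2.
- DIBAL-H at −78 °C followed in the same flask by Ac2O, pyridine and DMAP (reductive acetylation) should give the α-acetoxy ether (3R)-1-acetoxy-3-(tert-butyldiphenylsilyloxy)-5-phenylpentyl (R)-1-iodopent-4-en-2-yl ether F3.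
- Ionisation of F3 with BF3·OEt2/AcOH in cyclohexane regenerates ion 8 unimolecularly and should give 9.

**Step 7.**
- What may go wrong:
  - migration of the acetyl group to the oxygen freed at C6' while it is still a zinc alkoxide;
  - protonolysis of the carbon–zinc bond before β-elimination.
- Fallback: the temporary ring is dropped altogether. The same C5'–C6' bond is made by an acyl-anion/epoxide union, and a directed hydride transfer then places the acetyl group.
- It sets out from 7 and 2 and comes back to the route at 11.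
- Thioacetalisation of 7 (propane-1,3-dithiol, MgBr2·OEt2) should give 2-[(2R)-2-(tert-butyldiphenylsilyloxy)-4-phenylbutyl]-1,3-dithiane F4.
- NaOH should close 2 to (R)-2-allyloxirane F5.
- Lithiation of F4 (t-BuLi, THF/HMPA, −78 °C) and opening of F5 at its CH2 terminus should give (2R)-1-{2-[(2R)-2-(tert-butyldiphenylsilyloxy)-4-phenylbutyl]-1,3-dithian-2-yl}pent-4-en-2-ol F6.
- MeI and CaCO3 in aqueous MeCN should unmask (4R,8R)-8-(tert-butyldiphenylsilyloxy)-4-hydroxy-10-phenyldec-1-en-6-one F7.
- An Evans–Tishchenko reduction of F7 (SmI2 cat., MeCHO, THF, −10 °C) transfers hydride within the C4' hemiacetal chelate. This should set C6' anti to C4' and leave the acetyl group on O4', which is 11.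

**Step 11.**
- What may go wrong:
  - self-metathesis of the terminal olefin;
  - low turnover at the hindered oxygen-flanked vinyl group;
  - migration of the double bond along the chain.
- Fallback: the lactone is built on the chain instead of being attached ready-made.
- It sets out from 11 and comes back to the route at 18.
- TESCl and imidazole should give (4R,6S,8R)-8-(tert-butyldiphenylsilyloxy)-10-phenyl-6-(triethylsilyloxy)dec-1-en-4-yl acetate F8. This protection is needed because a free O6' could add back to the enal in an oxa-Michael closure.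
- Cross-metathesis of F8 with crotonaldehyde (second-generation Hoveyda–Grubbs catalyst) should give (2E,5R,7S,9R)-9-(tert-butyldiphenylsilyloxy)-1-oxo-11-phenyl-7-(triethylsilyloxy)undec-2-en-5-yl acetate F9.
- Brown allylboration of F9 with the same (−)-Ipc2B(allyl) and a non-basic oxidative work-up should give (4S,5E,8R,10S,12R)-12-(tert-butyldiphenylsilyloxy)-4-hydroxy-14-phenyl-10-(triethylsilyloxy)tetradeca-1,5-dien-8-yl acetate F10.
- Acryloyl chloride and Et3N should give (4S,5E,8R,10S,12R)-8-acetoxy-12-(tert-butyldiphenylsilyloxy)-14-phenyl-10-(triethylsilyloxy)tetradeca-1,5-dien-4-yl acrylate F11.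
- Ring-closing metathesis of F11 (second-generation Grubbs catalyst RuCl2(=CHPh)(PCy3)(SIMes), CH2Cl2, reflux) should give the 6'-O-triethylsilyl 8'-O-tert-butyldiphenylsilyl ether of the target F12.
- HF·pyridine should remove both silyl groups from F12 and give 18.

**Further compounds**

F1 | step 6 | (R)-3-(tert-butyldiphenylsilyloxy)-5-phenylpentanoic acid | OC(=O)C[C@H](O[Si](c1ccccc1)(c1ccccc1)C(C)(C)C)CCc1ccccc1
F2 | step 6 | (R)-1-iodopent-4-en-2-yl (R)-3-(tert-butyldiphenylsilyloxy)-5-phenylpentanoate | IC[C@@H](CC=C)OC(=O)C[C@H](O[Si](c1ccccc1)(c1ccccc1)C(C)(C)C)CCc1ccccc1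
F3 | step 6 | (3R)-1-acetoxy-3-(tert-butyldiphenylsilyloxy)-5-phenylpentyl (R)-1-iodopent-4-en-2-yl ether (both acetal epimers) | IC[C@@H](CC=C)OC(OC(C)=O)C[C@H](O[Si](c1ccccc1)(c1ccccc1)C(C)(C)C)CCc1ccccc1
F4 | step 7 | 2-[(2R)-2-(tert-butyldiphenylsilyloxy)-4-phenylbutyl]-1,3-dithiane | C1CSC(C[C@H](O[Si](c2ccccc2)(c2ccccc2)C(C)(C)C)CCc2ccccc2)SC1
F5 | step 7 | (R)-2-allyloxirane | C=CC[C@@H]1CO1
F6 | step 7 | (2R)-1-{2-[(2R)-2-(tert-butyldiphenylsilyloxy)-4-phenylbutyl]-1,3-dithian-2-yl}pent-4-en-2-ol | C=CC[C@@H](O)CC1(C[C@H](O[Si](c2ccccc2)(c2ccccc2)C(C)(C)C)CCc2ccccc2)SCCCS1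
F7 | step 7 | (4R,8R)-8-(tert-butyldiphenylsilyloxy)-4-hydroxy-10-phenyldec-1-en-6-one | C=CC[C@@H](O)CC(=O)C[C@H](O[Si](c1ccccc1)(c1ccccc1)C(C)(C)C)CCc1ccccc1
F8 | step 11 | (4R,6S,8R)-8-(tert-butyldiphenylsilyloxy)-10-phenyl-6-(triethylsilyloxy)dec-1-en-4-yl acetate | CC(=O)O[C@H](CC=C)C[C@H](O[Si](CC)(CC)CC)C[C@H](O[Si](c1ccccc1)(c1ccccc1)C(C)(C)C)CCc1ccccc1
F9 | step 11 | (2E,5R,7S,9R)-9-(tert-butyldiphenylsilyloxy)-1-oxo-11-phenyl-7-(triethylsilyloxy)undec-2-en-5-yl acetate | CC(=O)O[C@H](C/C=C/C=O)C[C@H](O[Si](CC)(CC)CC)C[C@H](O[Si](c1ccccc1)(c1ccccc1)C(C)(C)C)CCc1ccccc1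
F10 | step 11 | (4S,5E,8R,10S,12R)-12-(tert-butyldiphenylsilyloxy)-4-hydroxy-14-phenyl-10-(triethylsilyloxy)tetradeca-1,5-dien-8-yl acetate | CC(=O)O[C@H](C/C=C/[C@@H](O)CC=C)C[C@H](O[Si](CC)(CC)CC)C[C@H](O[Si](c1ccccc1)(c1ccccc1)C(C)(C)C)CCc1ccccc1
F11 | step 11 | (4S,5E,8R,10S,12R)-8-acetoxy-12-(tert-butyldiphenylsilyloxy)-14-phenyl-10-(triethylsilyloxy)tetradeca-1,5-dien-4-yl acrylate | CC(=O)O[C@H](C/C=C/[C@@H](OC(=O)C=C)CC=C)C[C@H](O[Si](CC)(CC)CC)C[C@H](O[Si](c1ccccc1)(c1ccccc1)C(C)(C)C)CCc1ccccc1
F12 | step 11 | 6'-O-triethylsilyl 8'-O-tert-butyldiphenylsilyl ether of the target | CC(=O)O[C@H](C/C=C/[C@@H]1CC=CC(=O)O1)C[C@H](O[Si](CC)(CC)CC)C[C@H](O[Si](c1ccccc1)(c1ccccc1)C(C)(C)C)CCc1ccccc1
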